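The ketone carbon of the side chain and the carboxyl carbon stand 1,5 to each other across benzene carbons C1 and C6 and the benzylic CH2, so both can be carbonyl groups of one six-membered anhydride ring, 6,8-dimethoxyisochroman-1,3-dione. The synthesis rests on making the bond between the ketone carbon and the undecyl chain by a palladium-catalysed acyl Negishi opening of this anhydride with undecylzinc bromide. Palladium should insert at the unconjugated carbonyl next to the CH2 (C3 of the isochroman), not at the hindered, conjugated aroyl carbonyl (C1), so one operation forms the ketone and sets the benzoic acid free. Chelation-directed demethylation of the methoxy group next to the carboxyl group then gives the target.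

Key step: step 3

Step 1
Reactants: 1 2,4-dimethoxy-6-methylbenzoic acid
Product: 3 2-(carboxymethyl)-4,6-dimethoxybenzoic acid, via benzylic dianion 2 (not isolated)
Conditions: LDA (2.3 equiv), THF, −78 → −20 °C; CO2 (g), −78 °C → rt; 2 M HCl
Reagents that add atoms: carbon dioxide, O=C=O
Why: The lithium carboxylate acidifies and directs deprotonation of the ortho methyl group (lateral lithiation of an o-toluic acid), and the benzylic carbanion of 2 is carboxylated by CO2 to the homophthalic acid; a doubly carboxylated by-product would lose CO2 again on acidic work-up.

Step 2
Reactants: 3 2-(carboxymethyl)-4,6-dimethoxybenzoic acid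
Product: 4 6,8-dimethoxyisochroman-1,3-dione
Conditions: Ac2O (1.5 equiv), toluene, reflux
Reagents that add atoms: none
Why: Acetic anhydride forms a mixed anhydride that closes by intramolecular acyl transfer to the six-membered cyclic anhydride (cyclodehydration of a homophthalic acid); no base is present, so the acidic C4 methylene should not self-condense.

Step 3
Reactants: 4 6,8-dimethoxyisochroman-1,3-dione; 5 1-bromoundecane
Product: 7 2,4-dimethoxy-6-(2-oxotridecyl)benzoic acid, via undecylzinc bromide 6 (not isolated)
Conditions: 5, Zn dust, LiCl, THF, 50 °C; then added slowly to 4, PdCl2(PPh3)2 (5 mol %), THF, 0 °C → rt; 1 M HCl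
Reagents that add atoms: none
Why: PdCl2(PPh3)2 is reduced by the zinc reagent to zerovalent palladium, which inserts into the C3 acyl–oxygen bond of anhydride 4 to give an acylpalladium carboxylate; transmetalation from 6 and reductive elimination then form the bond between the ketone carbon and the undecyl CH2 and leave the ring-opened zinc carboxylate, which is protonated on work-up. The closest known reaction type is the palladium-, nickel- or rhodium-catalysed alkylative opening of cyclic succinic and glutaric anhydrides with organozinc reagents, an acyl Negishi coupling that gives keto acids. No ring is closed (the anhydride ring is opened) and no stereocenter is formed. The step needs regioselectivity for C3 over C1: C3 is an unhindered, unconjugated alkanoyl carbonyl, whereas C1 is conjugated with the electron-rich dimethoxyarene and shielded by the 8-methoxy group, the same preference that amines and alcohols show with homophthalic anhydrides. It also needs the coupling to outrun protonolysis of 6 by the acidic C4 methylene and loss of CO from the arylacetylpalladium intermediate; the low kinetic basicity of alkylzinc halides, the slow addition of 6 and a temperature of 0 °C to rt should secure this.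

Step 4
Reactants: 7 2,4-dimethoxy-6-(2-oxotridecyl)benzoic acid
Product: 8 2-hydroxy-4-methoxy-6-(2-oxotridecyl)benzoic acid
Conditions: BCl3 (3 equiv), CH2Cl2, −78 → 0 °C; ice-water
Reagents that add atoms: none
Why: Boron binds the carboxyl group and the neighbouring methoxy oxygen in a six-membered chelate and chloride then removes only that methyl group (chelation-directed ortho-demethylation of an o-methoxyaryl carbonyl compound), while the 4-methoxy group cannot chelate and should stay.

Compound list
1 | 2,4-dimethoxy-6-methylbenzoic acid | Cc1cc(OC)cc(OC)c1C(=O)O | starting material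
2 | benzylic dianion of 1 (lithium 2-(lithiomethyl)-4,6-dimethoxybenzoate) | [Li]Cc1cc(OC)cc(OC)c1C(=O)O[Li] | intermediate
3 | 2-(carboxymethyl)-4,6-dimethoxybenzoic acid | OC(=O)Cc1cc(OC)cc(OC)c1C(=O)O | intermediate
4 | 6,8-dimethoxyisochroman-1,3-dione | O=C1Cc2cc(OC)cc(OC)c2C(=O)O1 | intermediate
5 | 1-bromoundecane | CCCCCCCCCCCBr | starting material
6 | undecylzinc bromide | CCCCCCCCCCC[Zn]Br | intermediate
7 | 2,4-dimethoxy-6-(2-oxotridecyl)benzoic acid | CCCCCCCCCCCC(=O)Cc1cc(OC)cc(OC)c1C(=O)O | intermediate
8 | 2-hydroxy-4-methoxy-6-(2-oxotridecyl)benzoic acid | CCCCCCCCCCCC(=O)Cc1cc(OC)cc(O)c1C(=O)O | target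

Total step count: 4. Longest linear sequence: 4 steps (1 → 3 → 4 → 7 → 8); 5 enters in step 3.

Steps most likely to fail

Step 3. The zinc reagent may act as a base toward the acidic C4 methylene, so that the anhydride is enolised and self-condenses. Palladium may also lose CO from the arylacetyl intermediate or insert at C1. The fallback sets out from 4 and comes back at 7. Anhydride 4 is opened with N,O-dimethylhydroxylamine (free base, CH2Cl2, 0 °C → rt), which should attack C3 as other amines do, to give 2-{2-[methoxy(methyl)amino]-2-oxoethyl}-4,6-dimethoxybenzoic acid F1. Undecylmagnesium bromide F2, made from 5 and Mg in THF, is then added in excess (about 3 equiv, THF, −20 → 0 °C). The first equivalent forms the magnesium carboxylate and a further one adds to the amide to give the stable chelate (Weinreb ketone synthesis). Acidic work-up should give 7.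

Step 4. BCl3 may activate the carboxyl group and drive cyclodehydration of the δ-keto acid to the enol lactone, or the ether cleavage may be incomplete. The fallback sets out from 7 and comes back at 8. Compound 7 is cyclodehydrated on purpose (Ac2O, reflux) to 6,8-dimethoxy-3-undecyl-1H-isochromen-1-one F3. BCl3 (CH2Cl2, −78 → 0 °C) should then cleave only the 8-methoxy group, which is peri to the lactone carbonyl, to give 8-hydroxy-6-methoxy-3-undecyl-1H-isochromen-1-one F4. Hydrolysis of the enol lactone (KOH, aq. EtOH, reflux) and cold acidification (HCl, 0 °C) should give 8.

Step 1. Lateral deprotonation of the poorly soluble lithium carboxylate may be incomplete, or proton transfer during the gas quench may return starting acid. The fallback sets out from 1 and comes back at 3. Compound 1 is esterified (MeI, K2CO3, DMF) to methyl 2,4-dimethoxy-6-methylbenzoate F5. The soluble ester is deprotonated at the methyl group with LDA (2.1 equiv, THF, −78 °C) and the anion is trapped with methyl chloroformate to give methyl 2-(2-methoxy-2-oxoethyl)-4,6-dimethoxybenzoate F6. Saponification of both esters (KOH, aq. EtOH, reflux; then HCl) should give 3.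

Further compounds
F1 | step 3 | 2-{2-[methoxy(methyl)amino]-2-oxoethyl}-4,6-dimethoxybenzoic acid | CON(C)C(=O)Cc1cc(OC)cc(OC)c1C(=O)O
F2 | step 3 | undecylmagnesium bromide | CCCCCCCCCCC[Mg]Br
F3 | step 4 | 6,8-dimethoxy-3-undecyl-1H-isochromen-1-one | CCCCCCCCCCCC1=Cc2cc(OC)cc(OC)c2C(=O)O1
F4 | step 4 | 8-hydroxy-6-methoxy-3-undecyl-1H-isochromen-1-one | CCCCCCCCCCCC1=Cc2cc(OC)cc(O)c2C(=O)O1
F5 | step 1 | methyl 2,4-dimethoxy-6-methylbenzoate | Cc1cc(OC)cc(OC)c1C(=O)OC
F6 | step 1 | methyl 2-(2-methoxy-2-oxoethyl)-4,6-dimethoxybenzoate | COC(=O)Cc1cc(OC)cc(OC)c1C(=O)OC
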